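## The problem

The target is a 2′,4′-dihydroxy-6′-methoxychalcone. Ring A carries at A4, between the two hydroxyl-bearing carbons A3 and A5, the C5 methine of a 1,7-bis(4-hydroxyphenyl)hept-6-ene chain, and at A6, between A5 and the methoxy carbon A1, the 4-hydroxycinnamoyl group. C5 is the only stereocentre (R; ring A > C6 alkenyl > C4 alkyl > H), so nothing in the molecule can direct it. It has to come from a reagent, a catalyst or a resolved relay centre. Because it is both benzylic and allylic, it must not meet strong base or radical conditions once set. The position of C5 is awkward: electrophilic substitution of a 5-methoxyresorcinol goes next to the methoxy group, not between the two oxygens. The sensitive groups are the 2′-hydroxychalcone (closes to the flavanone in acid or base), the electron-rich styrene flanked by ortho phenols (closes to a flavan in strong acid) and five oxidisable phenols. These call for protection to the end and a mild release. The feature that makes the key step possible is that A3 (oxygen) and A4 (carbon C5) are neighbours and A4 is flanked on the other side by the oxygen on A5. This is the pattern left by carbonyl addition across a 3-alkoxyaryne, and C5–C6=C7–aryl is then a cinnamaldehyde whose carbonyl carbon is C5. A bond from the A3 oxygen to C7 gives a 2-aryl-2H-chromene, and its allylic C7–O bond can later be broken by attack at C5. Once A3 and A5 carry the same group, A2 and A6 become equivalent by rotation about the A4–C5 bond, so the acyl group can be placed without a regiochemical question.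

## Retrosynthesis

**29 from 28.** The last cut removes five methoxymethyl (MOM) ethers from pentaether 28. Acetals are chosen because they have to survive fluoride, organomagnesium and organolithium reagents, an iodinating agent and an oxidant. Silyl ethers would be lost in the fluoride step and, on ring A, would migrate to carbon on ortho-metalation. The forward step needs dilute acid that spares the chalcone and the styrene.

**28 from 25 and 12.** The A6–carbonyl bond is cut, leading through carbinol 27 to aryllithium 26 (from iodide 25) and enal 12, the same enal that serves in the key step. Friedel–Crafts or Fries acylation would expose MOM ethers and the styrene to Lewis acid. Direct lithiation of 24 would compete with removal of the acidic C5–H. Iodide 25 comes from symmetric tetraether 24, in which A2 and A6 are equivalent. The forward steps need halogen–metal exchange faster than any proton transfer, and a neutral oxidation.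

**24 and 23 from 17 and 21.** The C4–C5 bond is cut and the A3 oxygen is reconnected to C7. In the forward sense bromide 21, as its Grignard reagent 22, attacks C5 of flavene 17 in an SN2′ manner and releases phenol 23, which is capped to 24. This one cut installs the chain, unveils the styrene with its aryl group and frees the phenol. Conjugate-addition routes to the same centre need extra redox steps afterwards. The precursors are an achiral chain piece and a rigid bicycle with one stereocentre. The forward reaction must be γ-selective, anti-stereospecific and E-selective; it has not been shown on 2H-chromenes and is treated as the one unproven step.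

**17 from 16.** The relay centre C7 is formed without control. A dynamic, enantioconvergent opening of 16 would need the chromene to racemise at the temperature of organocopper chemistry, which is not expected, and anti-SN2′ attack is stereospecific. The racemate 16 is therefore resolved by chromatography to (S)-17, whose configuration is then transmitted to C5. The antipode should be returnable to 16 by light or heat through achiral quinone methide 15.

**16 from 10 and 12 (key disconnection).** The A3–O, A4–C5 and O–C7 bonds are cut together. Aryne 13, released from o-silylaryl triflate 10, takes up the carbonyl group of 12 through benzoxete 14 and quinone methide 15. No other cut makes three skeletal bonds and the pyran ring from two simple partners, or places carbon regiospecifically between the two oxygens. The forward reaction needs oxygen attack at the aryne carbon remote from the MOM ether.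

**10 from 1.** Triflate 10 is the MOM ether of phenol 9, which comes from bromoresorcinol 5 by silylation, retro-Brook shift and triflation. Only one silyl group can migrate, so the symmetric diol is desymmetrised without a statistical mono-protection. Bromide 5 comes from 4, made by lithiation of bis-MOM ether 2 between its two acetal groups, and 2 comes from 1. This avoids a directed lithiation that would have to choose between a MOM and a methyl ether.

**21 from 18; 12 from 11.** Bromide 21 comes from acid 18 through alcohols 19 and 20 by reduction, phenol protection and bromination. Enal 12 is the MOM ether of 11.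

## Roads not taken

**Alternative 1:** The cut is the A5–A6 bond, so that ring A unfolds to 2-pyrone A1, which already carries the C5 chain at its 3-position and a cinnamoylmethyl side chain at its 6-position. In the forward key step methoxide opens the lactone, the side-chain carbanion acylates the former lactone carbonyl in a Claisen-type closure, and aromatisation gives acylphloroglucinol A2. Merits: the acyl group, the substitution pattern and the stereocentre are all present when the ring forms, and no substitution or aryl-metal chemistry is needed on a finished ring. Weak points: A1 is hardly simpler than the target, its C5 centre must be set by a separate asymmetric step on a pyrone side chain, and its enone and triketone-type array must survive methoxide. A2 also emerges with A1–OH and A5–OH both free and both chelated to the ketone, so the single O-methylation at A1 rests on hindrance alone. Comparison: this road is better in avoiding the iodination and lithiation endgame and, if C5 is set catalytically, the resolution. The chosen plan sets against it a methoxy group present from the first compound and a three-bond key step from two simple partners.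

**Alternative 2:** The cut is through the A2–A3 and A4–A5 bonds, giving cyclobutenone A3 and chiral siloxyalkyne A4. In the forward key step A3 opens thermally to a vinylketene that takes up A4, and a 6π closure gives resorcinol monosilyl ether A5. Merits: the regiochemistry is fixed by the benzannulation, the A3 and A5 oxygens come out differentiated, and the stereocentre is made beforehand by established asymmetric chemistry, with no resolution and no unproven step at C5. Weak points: the stereocentre of A4 is propargylic and allylic and must survive the strong base of ynol ether synthesis and the heat of the annulation. A5 still lacks the C7 aryl group and the acyl group, so a cross-metathesis and an acylation follow. Silyl ethers on ring A would not tolerate ortho-lithiation. Comparison: this road is better in stereochemical security. The chosen plan sets against it that the aryl–C3 unit and the ring A pattern arrive in one step, with a shorter path to the full diarylheptene.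

**Alternative 3:** The cut is through the C3–C4 and C5–C6 bonds across ring A styrene A6, with alkyl iodide A8 and bromostyrene A7 as partners. In the forward key step, a nickel-catalysed reductive coupling, the 3-arylpropyl radical adds to the terminal carbon of A6 and the benzylic radical at C5 is captured by a chiral alkenylnickel species to give A9. Merits: three achiral pieces are joined in one step, C5 is set catalytically in the bond-forming event, and A9 lacks only the cinnamoyl group. On paper this is the shortest road and needs no resolution, and in both respects it is better than the chosen plan. Weak points: A6 has two ortho silyloxy groups, so the vinyl group is twisted and the C5 radical is hindered and electron-rich. Capture and enantioselection at such a centre lie outside what this reaction type has shown. Direct alkyl–alkenyl coupling competes, and the silyl ethers of A9 block the lithiation route to the ketone. Comparison: both plans contain one unproven step. The chosen plan sets against the better step count that its unproven step only has to transmit a configuration fixed beforehand, not create it, and that the reacting centres of its key step are unhindered.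

Key step: step 7

Remark on the chemistry (assumption): 2-aryl-2H-chromenes such as 16 and 17 are taken to keep their configuration in the dark at or below room temperature and to racemise only by light or heat through 15. The (S) enantiomer is identified by chiroptical comparison with calculation before use.

Step 1
Reactants: 1 5-methoxybenzene-1,3-diol (5-methoxyresorcinol)
Product: 2 1-methoxy-3,5-bis(methoxymethoxy)benzene
Conditions: MOMCl, i-Pr2NEt, CH2Cl2, 0 °C → rt
Reagents that add atoms: chloromethyl methyl ether (COCCl)
Why: Double O-alkylation of the phenols under amine base; the two acetal groups later act as the directing pair for lithiation.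

Step 2
Reactants: 2 1-methoxy-3,5-bis(methoxymethoxy)benzene
Product: 4 2-bromo-5-methoxy-1,3-bis(methoxymethoxy)benzene, via aryllithium 3 (not isolated)
Conditions: n-BuLi, THF, 0 °C; then BrCH2CH2Br, −78 °C → rt
Reagents that add atoms: 1,2-dibromoethane (BrCCBr)
Why: Directed ortho-metalation goes to the position between the two chelating MOM ethers in preference to those next to the methoxy group, and the aryllithium is brominated by 1,2-dibromoethane with loss of ethene; the symmetry of 2 is kept.

Step 3
Reactants: 4 2-bromo-5-methoxy-1,3-bis(methoxymethoxy)benzene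
Product: 5 2-bromo-5-methoxybenzene-1,3-diol
Conditions: HCl (aq., cat.), MeOH, 40 °C
Reagents that add atoms: none
Why: Acid-catalysed acetal exchange with methanol frees both phenols for silylation; the bromine marks the carbon that will carry silicon.

Step 4
Reactants: 5 2-bromo-5-methoxybenzene-1,3-diol
Product: 9 3-hydroxy-5-methoxy-2-(trimethylsilyl)phenyl trifluoromethanesulfonate, via bis(trimethylsilyl) ether 6 (not isolated), via lithium phenoxide 7 (not isolated), via silyl ether triflate 8 (not isolated)
Conditions: (Me3Si)2NH, THF, 65 °C, then evaporation; n-BuLi, THF, −78 °C; Tf2O, −78 → 0 °C; aq. NaHCO3, then MeOH, silica gel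
Reagents that add atoms: hexamethyldisilazane (C[Si](C)(C)N[Si](C)(C)C); trifluoromethanesulfonic anhydride (O=S(=O)(OS(=O)(=O)C(F)(F)F)C(F)(F)F)
Why: Standard preparation of an o-silylaryl triflate from an o-bromophenol by O-silylation, bromine–lithium exchange, retro-Brook (O→C) shift of one silyl group and O-triflation of the freed phenoxide; only one silyl group can migrate, so the diol is desymmetrised, and the remaining labile aryl silyl ether is hydrolysed on work-up.

Step 5
Reactants: 9 3-hydroxy-5-methoxy-2-(trimethylsilyl)phenyl trifluoromethanesulfonate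
Product: 10 5-methoxy-3-(methoxymethoxy)-2-(trimethylsilyl)phenyl trifluoromethanesulfonate
Conditions: MOMCl, i-Pr2NEt, CH2Cl2, −20 → 0 °C
Reagents that add atoms: chloromethyl methyl ether (COCCl)
Why: O-alkylation under weak amine base at low temperature, so that the phenoxide next to silicon does not undergo the reverse (C→O) silyl shift; MOM is the fluoride-stable, inductively withdrawing group that will steer the aryne.

Step 6
Reactants: 11 (E)-3-(4-hydroxyphenyl)prop-2-enal
Product: 12 (E)-3-[4-(methoxymethoxy)phenyl]prop-2-enal
Conditions: MOMCl, i-Pr2NEt, CH2Cl2, 0 °C → rt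
Reagents that add atoms: chloromethyl methyl ether (COCCl)
Why: O-alkylation of the phenol; the aldehyde and the E alkene are untouched, and the acetal tolerates fluoride in the next step.

Step 7
Reactants: 10 5-methoxy-3-(methoxymethoxy)-2-(trimethylsilyl)phenyl trifluoromethanesulfonate; 12 (E)-3-[4-(methoxymethoxy)phenyl]prop-2-enal
Product: 16 racemic 7-methoxy-5-(methoxymethoxy)-2-[4-(methoxymethoxy)phenyl]-2H-chromene, via aryne 13 (not isolated), via benzoxete 14 (not isolated), via quinone methide 15 (not isolated)
Conditions: CsF, MeCN, rt → 40 °C, 12 in excess, slow addition of 10, dark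
Reagents that add atoms: none
Why: Fluoride attacks silicon of 10 and the aryl anion expels triflate to give aryne 13, whose triple bond is distorted by the inductively withdrawing MOM ether so that the remote carbon (A3) is the electrophilic end and negative charge is best placed on A4 next to oxygen. The carbonyl oxygen of 12 therefore bonds to A3 and the A4 carbanion closes on the carbonyl carbon (formal [2+2], benzoxete 14), which opens in a thermal 4π process to vinyl quinone methide 15. The closest known reaction type is the annulation of arynes with α,β-unsaturated aldehydes to 2H-chromenes, together with distal attack of nucleophiles on 3-alkoxyarynes. The pyran ring closes by thermal disrotatory oxa-6π electrocyclisation of the cis-dienone (O–C7 bond), which restores the aromaticity of ring A. The one new stereocentre (C7, position 2 of the chromene) has no controlling element and forms as the racemate; it serves only as a relay and is resolved in step 8. The step needs regioselective addition to the aryne, which the MOM ether on A5 secures against the weak opposing influence of the remote methoxy group, and capture of the aryne by a weakly nucleophilic aldehyde, which excess 12 and slow release of 13 support. C5 thus arrives between two differentiated oxygens, where electrophilic substitution of 1 would not place it, and the C5–C6=C7–aryl unit comes with it.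

Step 8
Reactants: 16 racemic 7-methoxy-5-(methoxymethoxy)-2-[4-(methoxymethoxy)phenyl]-2H-chromene
Product: 17 (2S)-7-methoxy-5-(methoxymethoxy)-2-[4-(methoxymethoxy)phenyl]-2H-chromene
Conditions: preparative SFC, amylose tris(3,5-dimethylphenylcarbamate) phase, CO2/MeOH, 30 °C, dark
Reagents that add atoms: none
Why: Resolution by chromatography on a chiral polysaccharide phase, the practical choice for a neutral chromene with no handle for salt formation; no bond changes, and the unwanted enantiomer should be returnable to 16 by light- or heat-induced opening to achiral 15 and reclosure.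

Step 9
Reactants: 18 4-(4-hydroxyphenyl)butanoic acid
Product: 19 4-(4-hydroxybutyl)phenol
Conditions: BH3·SMe2, THF, 0 °C → rt; H2O work-up
Reagents that add atoms: none
Why: Chemoselective borane reduction of the carboxylic acid to the primary alcohol; the phenol only consumes hydride and is returned on work-up.

Step 10
Reactants: 19 4-(4-hydroxybutyl)phenol
Product: 20 4-[4-(methoxymethoxy)phenyl]butan-1-ol
Conditions: MOMCl, K2CO3, acetone, 0 °C → rt
Reagents that add atoms: chloromethyl methyl ether (COCCl)
Why: Carbonate deprotonates only the phenol, so O-alkylation is selective for the phenoxide over the primary alcohol.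

Step 11
Reactants: 20 4-[4-(methoxymethoxy)phenyl]butan-1-ol
Product: 21 1-(4-bromobutyl)-4-(methoxymethoxy)benzene
Conditions: CBr4, PPh3, CH2Cl2, 0 °C
Reagents that add atoms: carbon tetrabromide (BrC(Br)(Br)Br)
Why: Appel bromination of the primary alcohol under neutral conditions that spare the acetal.

Step 12
Reactants: 17 (2S)-7-methoxy-5-(methoxymethoxy)-2-[4-(methoxymethoxy)phenyl]-2H-chromene; 21 1-(4-bromobutyl)-4-(methoxymethoxy)benzene
Product: 23 2-[(1E,3R)-1,7-bis[4-(methoxymethoxy)phenyl]hept-1-en-3-yl]-5-methoxy-3-(methoxymethoxy)phenol, via Grignard reagent 22 (not isolated)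
Conditions: 21, Mg, THF, 40 °C; then 17, CuBr·SMe2 (20 mol%), Et2O/THF, −40 → 0 °C, slow addition, dark; aq. NH4Cl
Reagents that add atoms: none
Why: Proposed new method: a monovalent alkylcopper species formed from 22 is expected to add to C4 of the styrenic double bond of 17 on the face opposite the allylic C2–O1 bond, and the trivalent σ-allylcopper intermediate should expel the magnesium-bound aryloxide and reductively eliminate at the γ-carbon (anti-SN2′), so that the configuration of the relay centre passes to C5 (aryl pseudo-equatorial in the reacting half-chair, hence E alkene and R at C5 from (S)-17); the closest known reaction types are the copper-catalysed γ-substitution of allyl aryl ethers and the anti ring opening of oxabicyclic allylic ethers by Grignard reagents, neither yet shown on a 2H-chromene.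

Step 13
Reactants: 23 2-[(1E,3R)-1,7-bis[4-(methoxymethoxy)phenyl]hept-1-en-3-yl]-5-methoxy-3-(methoxymethoxy)phenol
Product: 24 2-[(1E,3R)-1,7-bis[4-(methoxymethoxy)phenyl]hept-1-en-3-yl]-5-methoxy-1,3-bis(methoxymethoxy)benzene
Conditions: MOMCl, i-Pr2NEt, CH2Cl2, 0 → 40 °C
Reagents that add atoms: chloromethyl methyl ether (COCCl)
Why: O-alkylation of the freed phenol; with A3 and A5 both as MOM ethers ring A regains local twofold symmetry, which makes A2 and A6 equivalent.

Step 14
Reactants: 24 2-[(1E,3R)-1,7-bis[4-(methoxymethoxy)phenyl]hept-1-en-3-yl]-5-methoxy-1,3-bis(methoxymethoxy)benzene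
Product: 25 4-[(1E,3R)-1,7-bis[4-(methoxymethoxy)phenyl]hept-1-en-3-yl]-2-iodo-1-methoxy-3,5-bis(methoxymethoxy)benzene
Conditions: NIS, MeCN, −20 → 0 °C, dark
Reagents that add atoms: N-iodosuccinimide (O=C1CCC(=O)N1I)
Why: Electrophilic aromatic iodination of the 1,3,5-trioxygenated ring, which is far more nucleophilic than the 4-alkoxyphenyl rings and the disubstituted styrene; A2 and A6 are interchanged by rotation about the A4–C5 bond, so a single mono-iodide should result, and acid-free conditions spare the acetals.

Step 15
Reactants: 25 4-[(1E,3R)-1,7-bis[4-(methoxymethoxy)phenyl]hept-1-en-3-yl]-2-iodo-1-methoxy-3,5-bis(methoxymethoxy)benzene; 12 (E)-3-[4-(methoxymethoxy)phenyl]prop-2-enal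
Product: 27 (2E)-1-[3-[(1E,3R)-1,7-bis[4-(methoxymethoxy)phenyl]hept-1-en-3-yl]-6-methoxy-2,4-bis(methoxymethoxy)phenyl]-3-[4-(methoxymethoxy)phenyl]prop-2-en-1-ol (mixture of carbinol epimers), via aryllithium 26 (not isolated)
Conditions: n-BuLi, THF, −78 °C; then 12, −78 °C; pH 7 buffer; used crude
Reagents that add atoms: none
Why: Iodine–lithium exchange at −78 °C is much faster than removal of the benzylic, allylic C5–H, and the chelated aryllithium adds 1,2 to the enal; the new carbinol centre forms without control and is erased in the next step, and the crude product is carried on because it ionises easily.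

Step 16
Reactants: 27 (2E)-1-[3-[(1E,3R)-1,7-bis[4-(methoxymethoxy)phenyl]hept-1-en-3-yl]-6-methoxy-2,4-bis(methoxymethoxy)phenyl]-3-[4-(methoxymethoxy)phenyl]prop-2-en-1-ol
Product: 28 (2E)-1-[3-[(1E,3R)-1,7-bis[4-(methoxymethoxy)phenyl]hept-1-en-3-yl]-6-methoxy-2,4-bis(methoxymethoxy)phenyl]-3-[4-(methoxymethoxy)phenyl]prop-2-en-1-one
Conditions: MnO2, CH2Cl2, rt, dark
Reagents that add atoms: none
Why: Mild heterogeneous oxidation of a doubly activated (benzylic and allylic) alcohol to the enone under neutral conditions; C5 and both styrenes are untouched.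

Step 17
Reactants: 28 (2E)-1-[3-[(1E,3R)-1,7-bis[4-(methoxymethoxy)phenyl]hept-1-en-3-yl]-6-methoxy-2,4-bis(methoxymethoxy)phenyl]-3-[4-(methoxymethoxy)phenyl]prop-2-en-1-one
Product: 29 (2E)-1-[3-[(1E,3R)-1,7-bis(4-hydroxyphenyl)hept-1-en-3-yl]-2,4-dihydroxy-6-methoxyphenyl]-3-(4-hydroxyphenyl)prop-2-en-1-one
Conditions: HCl (aq., 3 M), MeOH, rt, argon, dark
Reagents that add atoms: none
Why: Acid-catalysed acetal exchange removes the five MOM ethers; dilute acid at room temperature is the usual way to unmask 2′-hydroxy-6′-methoxychalcones with acid-sensitive alkenyl side chains, short contact should limit flavanone closure and hydroalkoxylation of the styrene, and C5 is not touched.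

## Compound list

1 | 5-methoxybenzene-1,3-diol (5-methoxyresorcinol) | COc1cc(O)cc(O)c1 | starting material
2 | 1-methoxy-3,5-bis(methoxymethoxy)benzene | COCOc1cc(OC)cc(OCOC)c1 | intermediate
3 | [4-methoxy-2,6-bis(methoxymethoxy)phenyl]lithium | [Li]c1c(OCOC)cc(OC)cc1OCOC | intermediate (not isolated)
4 | 2-bromo-5-methoxy-1,3-bis(methoxymethoxy)benzene | COCOc1cc(OC)cc(OCOC)c1Br | intermediate
5 | 2-bromo-5-methoxybenzene-1,3-diol | COc1cc(O)c(Br)c(O)c1 | intermediate
6 | [(2-bromo-5-methoxy-1,3-phenylene)bis(oxy)]bis(trimethylsilane) | COc1cc(O[Si](C)(C)C)c(Br)c(O[Si](C)(C)C)c1 | intermediate (not isolated)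
7 | lithium 5-methoxy-2-(trimethylsilyl)-3-[(trimethylsilyl)oxy]phenolate | [Li+].[O-]c1cc(OC)cc(O[Si](C)(C)C)c1[Si](C)(C)C | intermediate (not isolated)
8 | 5-methoxy-2-(trimethylsilyl)-3-[(trimethylsilyl)oxy]phenyl trifluoromethanesulfonate | COc1cc(O[Si](C)(C)C)c([Si](C)(C)C)c(OS(=O)(=O)C(F)(F)F)c1 | intermediate (not isolated)
9 | 3-hydroxy-5-methoxy-2-(trimethylsilyl)phenyl trifluoromethanesulfonate | COc1cc(O)c([Si](C)(C)C)c(OS(=O)(=O)C(F)(F)F)c1 | intermediate
10 | 5-methoxy-3-(methoxymethoxy)-2-(trimethylsilyl)phenyl trifluoromethanesulfonate | COc1cc(OCOC)c([Si](C)(C)C)c(OS(=O)(=O)C(F)(F)F)c1 | intermediate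
11 | (E)-3-(4-hydroxyphenyl)prop-2-enal | O=C/C=C/c1ccc(O)cc1 | starting material
12 | (E)-3-[4-(methoxymethoxy)phenyl]prop-2-enal | O=C/C=C/c1ccc(OCOC)cc1 | intermediate
13 | 1,2-didehydro-5-methoxy-3-(methoxymethoxy)benzene (aryne) | COC1=CC#CC(OCOC)=C1 | intermediate (not isolated)
14 | 5-methoxy-3-(methoxymethoxy)-2-[(E)-2-[4-(methoxymethoxy)phenyl]ethenyl]-2H-benzo[b]oxete | COc1cc(OCOC)c2C(/C=C/c3ccc(OCOC)cc3)Oc2c1 | intermediate (not isolated)
15 | 3-methoxy-5-(methoxymethoxy)-6-[(2E)-3-[4-(methoxymethoxy)phenyl]prop-2-en-1-ylidene]cyclohexa-2,4-dien-1-one | COC1=CC(=O)C(=C/C=C/c2ccc(OCOC)cc2)C(OCOC)=C1 | intermediate (not isolated)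
16 | racemic 7-methoxy-5-(methoxymethoxy)-2-[4-(methoxymethoxy)phenyl]-2H-chromene | COc1cc(OCOC)c2C=CC(c3ccc(OCOC)cc3)Oc2c1 | intermediate
17 | (2S)-7-methoxy-5-(methoxymethoxy)-2-[4-(methoxymethoxy)phenyl]-2H-chromene | COc1cc(OCOC)c2C=C[C@@H](c3ccc(OCOC)cc3)Oc2c1 | intermediate
18 | 4-(4-hydroxyphenyl)butanoic acid | OC(=O)CCCc1ccc(O)cc1 | starting material
19 | 4-(4-hydroxybutyl)phenol | OCCCCc1ccc(O)cc1 | intermediate
20 | 4-[4-(methoxymethoxy)phenyl]butan-1-ol | COCOc1ccc(CCCCO)cc1 | intermediate
21 | 1-(4-bromobutyl)-4-(methoxymethoxy)benzene | COCOc1ccc(CCCCBr)cc1 | intermediate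
22 | bromo[4-[4-(methoxymethoxy)phenyl]butyl]magnesium | COCOc1ccc(CCCC[Mg]Br)cc1 | intermediate (not isolated)
23 | 2-[(1E,3R)-1,7-bis[4-(methoxymethoxy)phenyl]hept-1-en-3-yl]-5-methoxy-3-(methoxymethoxy)phenol | COc1cc(O)c([C@@H](/C=C/c2ccc(OCOC)cc2)CCCCc2ccc(OCOC)cc2)c(OCOC)c1 | intermediate
24 | 2-[(1E,3R)-1,7-bis[4-(methoxymethoxy)phenyl]hept-1-en-3-yl]-5-methoxy-1,3-bis(methoxymethoxy)benzene | COc1cc(OCOC)c([C@@H](/C=C/c2ccc(OCOC)cc2)CCCCc2ccc(OCOC)cc2)c(OCOC)c1 | intermediate
25 | 4-[(1E,3R)-1,7-bis[4-(methoxymethoxy)phenyl]hept-1-en-3-yl]-2-iodo-1-methoxy-3,5-bis(methoxymethoxy)benzene | COc1cc(OCOC)c([C@@H](/C=C/c2ccc(OCOC)cc2)CCCCc2ccc(OCOC)cc2)c(OCOC)c1I | intermediate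
26 | [3-[(1E,3R)-1,7-bis[4-(methoxymethoxy)phenyl]hept-1-en-3-yl]-6-methoxy-2,4-bis(methoxymethoxy)phenyl]lithium | COc1cc(OCOC)c([C@@H](/C=C/c2ccc(OCOC)cc2)CCCCc2ccc(OCOC)cc2)c(OCOC)c1[Li] | intermediate (not isolated)
27 | (2E)-1-[3-[(1E,3R)-1,7-bis[4-(methoxymethoxy)phenyl]hept-1-en-3-yl]-6-methoxy-2,4-bis(methoxymethoxy)phenyl]-3-[4-(methoxymethoxy)phenyl]prop-2-en-1-ol (carbinol epimers) | COc1cc(OCOC)c([C@@H](/C=C/c2ccc(OCOC)cc2)CCCCc2ccc(OCOC)cc2)c(OCOC)c1C(O)/C=C/c1ccc(OCOC)cc1 | intermediate
28 | (2E)-1-[3-[(1E,3R)-1,7-bis[4-(methoxymethoxy)phenyl]hept-1-en-3-yl]-6-methoxy-2,4-bis(methoxymethoxy)phenyl]-3-[4-(methoxymethoxy)phenyl]prop-2-en-1-one | COc1cc(OCOC)c([C@@H](/C=C/c2ccc(OCOC)cc2)CCCCc2ccc(OCOC)cc2)c(OCOC)c1C(=O)/C=C/c1ccc(OCOC)cc1 | intermediate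
29 | (2E)-1-[3-[(1E,3R)-1,7-bis(4-hydroxyphenyl)hept-1-en-3-yl]-2,4-dihydroxy-6-methoxyphenyl]-3-(4-hydroxyphenyl)prop-2-en-1-one | COc1cc(O)c([C@@H](/C=C/c2ccc(O)cc2)CCCCc2ccc(O)cc2)c(O)c1C(=O)/C=C/c1ccc(O)cc1 | target

## Step count and least certain steps

Total: 17 steps (the resolution counted as one). Longest linear sequence: 13 steps (steps 1–5, 7, 8, 12–17).

**Step 12 (proposed new method).** Most likely failures:
- slow or no opening, because the endocyclic C–O bond lies close to the nodal plane of the alkene and an electron-rich aryloxide is only a modest leaving group;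
- loss of regiocontrol if the allylcopper intermediate equilibrates and couples at C7;
- erosion of enantiopurity if magnesium salts ionise the very electron-rich chromene to the achiral allyl cation before substitution;
- reaction through the half-chair with axial aryl, which would give the Z alkene with the opposite configuration at C5.

The fallback uses known chemistry and sets out from 2. Lithiation as in step 2 and quenching with DMF would give 4-methoxy-2,6-bis(methoxymethoxy)benzaldehyde F1. Claisen–Schmidt condensation (KOH, EtOH) with 1-[4-(methoxymethoxy)phenyl]ethan-1-one F2, made from 4′-hydroxyacetophenone and MOMCl, would give (E)-3-[4-methoxy-2,6-bis(methoxymethoxy)phenyl]-1-[4-(methoxymethoxy)phenyl]prop-2-en-1-one F3. Copper-catalysed asymmetric conjugate addition of Grignard reagent 22 (CuBr·SMe2, chiral ferrocenyl diphosphine, t-BuOMe, −75 °C; ligand enantiomer chosen for R) would give (3R)-3-[4-methoxy-2,6-bis(methoxymethoxy)phenyl]-1,7-bis[4-(methoxymethoxy)phenyl]heptan-1-one F4. NaBH4 reduction to (3R)-3-[4-methoxy-2,6-bis(methoxymethoxy)phenyl]-1,7-bis[4-(methoxymethoxy)phenyl]heptan-1-ol F5 and dehydration towards the aryl-conjugated E alkene (MsCl, Et3N, then DBU) comes back to the route at 24.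

**Step 7 (key step).** Most likely failures: the aldehyde oxygen is a weak nucleophile, so the aryne may be consumed by fluoride, solvent or self-reaction; quinone methide 15 may be intercepted by a second aryne before it cyclises; regiocontrol may be incomplete. The fallback sets out from 10 and lets the aryne take up a far better oxygen nucleophile. CsF in DMF followed by aqueous work-up would give 2-hydroxy-4-methoxy-6-(methoxymethoxy)benzaldehyde F6 by the same distal attack. Claisen–Schmidt condensation with ketone F2 of the first fallback would give (E)-3-[2-hydroxy-4-methoxy-6-(methoxymethoxy)phenyl]-1-[4-(methoxymethoxy)phenyl]prop-2-en-1-one F7. NaBH4 reduction would give 2-[(E)-3-hydroxy-3-[4-(methoxymethoxy)phenyl]prop-1-en-1-yl]-5-methoxy-3-(methoxymethoxy)phenol F8, which closes to the flavene on mild acid treatment, the classical flav-3-ene synthesis, and comes back to the route at 16.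

**Step 15.** Most likely failures: ionisation and decomposition of the doubly activated carbinol during work-up; quenching of 26 by proton transfer or by the butyl iodide formed in the exchange. The fallback sets out from 25 and acylates at the ketone oxidation level. Aryllithium 26 is treated with (E)-N-methoxy-N-methyl-3-[4-(methoxymethoxy)phenyl]prop-2-enamide F9, made from commercial 4-(methoxymethoxy)benzaldehyde by Horner–Wadsworth–Emmons olefination. This comes back to the route at 28 and bypasses both 27 and step 16.

**Step 17.** Most likely failures: oxa-Michael closure of the 2′-hydroxychalcone to the flavanone while the remote acetals are still being cleaved; acid-induced addition of an ortho phenol to the styrene. The fallback sets out from 25 and removes the acetals before the enone exists. Aryllithium 26 with N-methoxy-N-methylacetamide would give 1-[3-[(1E,3R)-1,7-bis[4-(methoxymethoxy)phenyl]hept-1-en-3-yl]-6-methoxy-2,4-bis(methoxymethoxy)phenyl]ethan-1-one F10. Acid methanolysis would give 1-[3-[(1E,3R)-1,7-bis(4-hydroxyphenyl)hept-1-en-3-yl]-2,4-dihydroxy-6-methoxyphenyl]ethan-1-one F11, which cannot form a flavanone. Claisen–Schmidt condensation with 4-hydroxybenzaldehyde (KOH, EtOH/H2O, then cold acidification) comes back to the route at 29.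

## Further compounds

F1 | step 12 | 4-methoxy-2,6-bis(methoxymethoxy)benzaldehyde | COCOc1cc(OC)cc(OCOC)c1C=O
F2 | step 12 | 1-[4-(methoxymethoxy)phenyl]ethan-1-one | CC(=O)c1ccc(OCOC)cc1
F3 | step 12 | (E)-3-[4-methoxy-2,6-bis(methoxymethoxy)phenyl]-1-[4-(methoxymethoxy)phenyl]prop-2-en-1-one | COCOc1cc(OC)cc(OCOC)c1/C=C/C(=O)c1ccc(OCOC)cc1
F4 | step 12 | (3R)-3-[4-methoxy-2,6-bis(methoxymethoxy)phenyl]-1,7-bis[4-(methoxymethoxy)phenyl]heptan-1-one | COCOc1cc(OC)cc(OCOC)c1[C@@H](CC(=O)c1ccc(OCOC)cc1)CCCCc1ccc(OCOC)cc1
F5 | step 12 | (3R)-3-[4-methoxy-2,6-bis(methoxymethoxy)phenyl]-1,7-bis[4-(methoxymethoxy)phenyl]heptan-1-ol (C1 epimers) | COCOc1cc(OC)cc(OCOC)c1[C@@H](CC(O)c1ccc(OCOC)cc1)CCCCc1ccc(OCOC)cc1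
F6 | step 7 | 2-hydroxy-4-methoxy-6-(methoxymethoxy)benzaldehyde | COCOc1cc(OC)cc(O)c1C=O
F7 | step 7 | (E)-3-[2-hydroxy-4-methoxy-6-(methoxymethoxy)phenyl]-1-[4-(methoxymethoxy)phenyl]prop-2-en-1-one | COCOc1cc(OC)cc(O)c1/C=C/C(=O)c1ccc(OCOC)cc1
F8 | step 7 | 2-[(E)-3-hydroxy-3-[4-(methoxymethoxy)phenyl]prop-1-en-1-yl]-5-methoxy-3-(methoxymethoxy)phenol | COCOc1cc(OC)cc(O)c1/C=C/C(O)c1ccc(OCOC)cc1
F9 | step 15 | (E)-N-methoxy-N-methyl-3-[4-(methoxymethoxy)phenyl]prop-2-enamide | CON(C)C(=O)/C=C/c1ccc(OCOC)cc1
F10 | step 17 | 1-[3-[(1E,3R)-1,7-bis[4-(methoxymethoxy)phenyl]hept-1-en-3-yl]-6-methoxy-2,4-bis(methoxymethoxy)phenyl]ethan-1-one | COc1cc(OCOC)c([C@@H](/C=C/c2ccc(OCOC)cc2)CCCCc2ccc(OCOC)cc2)c(OCOC)c1C(C)=O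
F11 | step 17 | 1-[3-[(1E,3R)-1,7-bis(4-hydroxyphenyl)hept-1-en-3-yl]-2,4-dihydroxy-6-methoxyphenyl]ethan-1-one | COc1cc(O)c([C@@H](/C=C/c2ccc(O)cc2)CCCCc2ccc(O)cc2)c(O)c1C(C)=O
A1 | alternative 1 | 3-[(1E,3R)-1,7-bis[4-(methoxymethoxy)phenyl]hept-1-en-3-yl]-4-(methoxymethoxy)-6-[(3E)-4-[4-(methoxymethoxy)phenyl]-2-oxobut-3-en-1-yl]-2H-pyran-2-one | O=C1OC(CC(=O)/C=C/c2ccc(OCOC)cc2)=CC(OCOC)=C1[C@@H](/C=C/c2ccc(OCOC)cc2)CCCCc2ccc(OCOC)cc2
A2 | alternative 1 | (2E)-1-[3-[(1E,3R)-1,7-bis[4-(methoxymethoxy)phenyl]hept-1-en-3-yl]-2,6-dihydroxy-4-(methoxymethoxy)phenyl]-3-[4-(methoxymethoxy)phenyl]prop-2-en-1-one | O=C(/C=C/c1ccc(OCOC)cc1)c1c(O)cc(OCOC)c([C@@H](/C=C/c2ccc(OCOC)cc2)CCCCc2ccc(OCOC)cc2)c1O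
A3 | alternative 2 | 3-methoxycyclobut-2-en-1-one | COC1=CC(=O)C1
A4 | alternative 2 | triisopropyl{[(3R)-3-ethenyl-7-[4-(triisopropylsilyloxy)phenyl]hept-1-yn-1-yl]oxy}silane | CC(C)[Si](OC#C[C@@H](C=C)CCCCc1ccc(O[Si](C(C)C)(C(C)C)C(C)C)cc1)(C(C)C)C(C)C
A5 | alternative 2 | 5-methoxy-2-[(3R)-7-[4-(triisopropylsilyloxy)phenyl]hept-1-en-3-yl]-3-(triisopropylsilyloxy)phenol | COc1cc(O[Si](C(C)C)(C(C)C)C(C)C)c([C@@H](C=C)CCCCc2ccc(O[Si](C(C)C)(C(C)C)C(C)C)cc2)c(O)c1
A6 | alternative 3 | 2-ethenyl-5-methoxy-1,3-bis(tert-butyldimethylsilyloxy)benzene | COc1cc(O[Si](C)(C)C(C)(C)C)c(C=C)c(O[Si](C)(C)C(C)(C)C)c1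
A7 | alternative 3 | (E)-1-(2-bromoethenyl)-4-(tert-butyldimethylsilyloxy)benzene | Br/C=C/c1ccc(O[Si](C)(C)C(C)(C)C)cc1
A8 | alternative 3 | 1-(3-iodopropyl)-4-(tert-butyldimethylsilyloxy)benzene | ICCCc1ccc(O[Si](C)(C)C(C)(C)C)cc1
A9 | alternative 3 | 2-[(1E,3R)-1,7-bis[4-(tert-butyldimethylsilyloxy)phenyl]hept-1-en-3-yl]-5-methoxy-1,3-bis(tert-butyldimethylsilyloxy)benzene | COc1cc(O[Si](C)(C)C(C)(C)C)c([C@@H](/C=C/c2ccc(O[Si](C)(C)C(C)(C)C)cc2)CCCCc2ccc(O[Si](C)(C)C(C)(C)C)cc2)c(O[Si](C)(C)C(C)(C)C)c1
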